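## Structural features

The target is a (3R)-isoflavanone. A 5,7-dihydroxychroman-4-one (benzene ring A fused to heterocycle ring C) carries benzene ring B on C3, and ring B is fused along C3'–C4' to a 2,2-dimethyl-2H-pyran (ring D). C3 is the only stereocentre and has no stereogenic neighbour in the target, although the route places a temporary one beside it at C4. H3 is both α to the C4 ketone and benzylic to ring B, so the centre is lost through the enol with any base and, more slowly, with acid. Other fragile points are the styrene-like C3''=C4'' alkene and the tertiary allylic aryl ether of ring D, the very electron-rich ring A, and the pair 2'-OH/C4=O, which can close to a hemiketal and dehydrate to a benzofuran with loss of C3. Ring B is a 1,2,3,4-tetrasubstituted benzene (C3 on C1', oxygen on C2', carbon on C3', oxygen on C4', hydrogen on C5' and C6'), and its two oxygens end differently: O2' as a free phenol, O4' as the ring D oxygen. The real difficulty is twofold: to tell O2' from O4' on a crowded ring, and to bring C3 intact to the last step. The key step uses the fact that the run C1'(alkyl)–C2'(O)–C3'(C)–C4'(O)–C5'H–C6'H maps atom for atom onto a vinylketene (C4', C1', C6', C5') and an oxygen-substituted alkyne (C2', C3'), which delivers O4' as a free phenol and O2' as a silyl ether.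

## Logic of the disconnections

**28 ⇒ 27 ⇒ 26.**
- Bonds cut: O2'–Si, and before it the O5–CH2 and O7–CH2 acetal bonds.
- Reason: all three phenols must be masked during C–C bond formation and oxidation.
- Order: the acetals go first so that O2' is still blocked while a Lewis acid is present and cannot attack C4.
- Gain: only the removal of acidic protons from the earlier steps.
- Demand: both steps must be brief and free of base, because C3 is enolisable in 26, 27 and 28.

**26 ⇒ 25 ⇒ 24.**
- Bonds cut: the C4=O π bond is exchanged for C4–H and O4–Si.
- Reason: at the carbinol level H3 is not acidic, so C3 tolerates amide bases, Grignard reagents, light and heat.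
- Gain: the racemisation problem is confined to the last three steps.
- Demand: O4 must be freed while the aryl O2'–Si(iPr)3 bond stays, without ionising the trioxygenated benzylic C4–O bond.
- Naked fluoride strips aryl silyl ethers first, and a hindered tert-butyldimethylsilyl ether would need acid strong enough to ionise C4. O4 therefore carries SiEt3, which yields to pyridine-buffered HF.

**24 ⇒ 21.**
- Bonds cut: O4'–C2'', with the alkene moved back from C3''=C4'' to C2''=C3''.
- Reason: an ortho-prenylphenol is the direct product of the annulation.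
- Gain: ring D is removed.
- Demand: only O4' may close, which is guaranteed because O2' is silylated.
- The oxidant must not abstract hydride from C4–H (benzylic to ring A) or C3–H (para-hydroxybenzylic in 21). An alkene-selective selenium electrophile is therefore preferred to a quinone.

**21 ⇒ 11 + 16.**
- Bonds cut: C1'–C2', C3'–C4' and C4'–C5'. A fourth ring bond, C1'–C6', is undone as a 1,2-shift of the vinyl group back to C4'.
- Reason: this is the only cut that removes all of ring B and builds the O2'/O4' distinction into the bond formation.
- Gain: one ring and the whole regiochemical problem, leaving two fragments of comparable size.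
- Demand: one orientation of the alkyne, a ketene source that spares H3, and a medium free of acid (toluene rather than a chlorinated solvent under light).

**16 ⇒ 13 ⇒ 12.**
- Bonds cut: O–Si, and the bond between the prenyl CH2 and the outer alkyne carbon.
- The oxygen-bearing alkyne carbon is the carbonyl carbon of 13. The other alkyne carbon is a one-carbon unit from dibromomethane, onto which the prenyl group migrates.
- Gain: a six-carbon commercial acid.
- Demand: addition to the ester must outrun deprotonation of its doubly activated CH2, and silylation must occur on oxygen.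

**11 ⇒ 9.**
- Bond cut: C=N2.
- Reason: 9 has a single enolisable position, so the diazo group can only go where it is needed.
- Demand: enolisation of an unsubstituted vinyl ketone without conjugate addition.

**9 ⇒ 8 ⇒ 7.**
- Bond cut: the acyl–vinyl C–C bond.
- Reason: an N-methoxy-N-methyl amide stops at mono-addition.
- Gain: return to the ester delivered by the ring-forming step.
- Demand: the liberated hydroxylamine must be kept from adding to the enone.

**7 ⇒ 6 ⇒ 5.**
- Bonds cut: O4–Si and C4–H.
- Reason: C4 is a sacrificial centre, but a single diastereomer keeps every intermediate homogeneous.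
- Demand: a non-basic reduction whose facial sense is set by a catalyst. This also turns any (3S) contaminant into a separable diastereomer.

**5 ⇒ 4.**
- Bond cut: C3–C4.
- Reason: umpolung of the formyl carbon closes ring C and sets C3 in one catalytic, redox-neutral step.
- Gain: one ring and the only lasting stereocentre.
- Demand: a carbene able to engage a formyl group flanked by two oxygens.

**4 ⇒ 2 + 3, 2 ⇒ 1.**
- Bonds cut: O1–C2, and the two acetal O–C bonds.
- Reason: the hydrogen-bonded hydroxyl of 1 is the last to react, so it stays free for the ether link.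
- Gain: three commercial compounds, 1, 3 and 12.

## Other disconnections considered

Alternative 1: The cut is C3–C4.
- **Forward step.** Sulfone aldehyde A1 would lose sulfinate under base to give ortho-quinone methide A2. A chiral triazolylidene bound to the formyl carbon would then add as an acyl anion equivalent to the exocyclic carbon of A2. Ring B would rearomatise and ring C would close to A3.
- **In favour.** Rings B and D arrive finished. C4 is formed at the ketone level, so no redox detour is needed. Only two acetals separate A3 from 28. On step economy this plan is clearly better than the chosen one.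
- **Equal point.** It relies on the same reluctant, doubly ortho-oxygenated formyl group as step 3.
- **Against.** C3 would be created already flanked by ketone and aryl group, in a flask that holds base, carbene, sulfinate and a 2'-phenoxide. These are the conditions that enolise A3. Facial control would have to act on a flat, short-lived acceptor whose exocyclic geometry is not fixed, and this ring closure has no close asymmetric model. A2 could also escape by return of sulfinate, by attack of a second phenoxide, or by a hydrogen shift.
- **Comparison.** The chosen plan sets C3 as a less acidic α-alkyl centre, stores it at the carbinol level and uses only well-understood mechanisms. It pays for this with roughly twice the number of steps.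

Alternative 2: The cut is C2–C3.
- **Forward step.** Diazo ketone A4 would lose N2 on dirhodium tetrakis[N-phthaloyl-(S)-tert-leucinate], Rh2(S-PTTL)4. The aryl(acyl)carbene carbon would insert into a C–H bond of one of the two equivalent ortho methoxy groups to give A5.
- **In favour.** The symmetry of ring A removes any site question. The C–H bond is activated by oxygen. The medium is neutral, so A5 should keep its configuration while it forms, which is equal to the chosen plan. A4 derives from a doubly activated methylene group that accepts the diazo group with a mild amine base, so it is easier to make and more stable than 11, which is better than the chosen plan. The route would also be shorter.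
- **Against.** Insertion into a primary C–H bond with formation of a six-membered ring is the least favourable combination for such carbenes. The carbene sits between two doubly ortho-substituted arenes. The methoxy oxygen can intercept it as a five-membered oxonium ylide that would collapse by a Stevens shift. Wolff rearrangement and attack on the ring D alkene also compete. The 5-O-methyl group left in A5 would need a boron halide on a racemisable, chromene-bearing ketone, and three different protecting groups mean three deprotections.
- **Comparison.** The chosen plan is longer but rests on a benzannulation of known regiochemistry, and it never creates C3 next to a ketone.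

Alternative 3: The cut is O1–C8a.
- **Forward step.** Bromo alcohol A6 would be closed to A7 with CuI, a phenanthroline ligand and Cs2CO3, by etherification on monovalent copper.
- **In favour.** C3 is stored at the carbinol level, exactly as in 24, which is equal to the chosen plan. Both centres could come from a reliable auxiliary-controlled aldol reaction. Rings B and D arrive complete. Because every phenol of A7 is an acetal, the O4 silyl group can be removed with plain fluoride, which is better than step 13. The route would be more convergent and probably somewhat shorter.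
- **Against.** The aryl bromide is very electron-rich and has a branched ortho substituent, so activation by copper would be slow and would call for prolonged heating with carbonate. Under those conditions the silyl group can migrate from O4 to the primary alkoxide, and debromination can compete. The brominated ring A aldehyde is not a commodity. The O2'/O4' distinction has to be solved separately when ring B is made.
- **Comparison.** The end games are nearly the same. The chosen plan wins only on the built-in differentiation of the ring B oxygens and loses on convergence.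

Key step: step 11

Assumption: the (5aS,10bR) triazolium salt is taken to give the (R) configuration at C3 of 5. If the sense of induction proves opposite, its (5aR,10bS) antipode, made from the other commercial enantiomer of cis-1-amino-2-indanol, is used instead.

Abbreviation: Chr = (3R,4S)-5,7-bis(methoxymethoxy)-4-(triethylsilyloxy)chroman-3-yl.

## Steps

Step 1
Reactants: 1 2,4,6-trihydroxybenzaldehyde
Product: 2 2-hydroxy-4,6-bis(methoxymethoxy)benzaldehyde
Conditions: MOMCl (2.1 equiv), iPr2NEt, CH2Cl2, 0 °C
Reagents that add atoms: chloromethyl methyl ether, COCCl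
Why: O-alkylation of phenols by an α-chloro ether; after the para and one ortho hydroxyl have reacted, the last hydroxyl is held in a hydrogen bond to the formyl oxygen and should stay free with two equivalents of reagent.

Step 2
Reactants: 2 2-hydroxy-4,6-bis(methoxymethoxy)benzaldehyde; 3 ethyl (E)-4-bromobut-2-enoate
Product: 4 ethyl (E)-4-[2-formyl-3,5-bis(methoxymethoxy)phenoxy]but-2-enoate
Conditions: K2CO3, DMF, 23 °C
Reagents that add atoms: none
Why: Williamson ether synthesis by SN2 attack on a primary allylic bromide; carbonate at room temperature is too weak to move or isomerise the E-enoate.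

Step 3
Reactants: 4 ethyl (E)-4-[2-formyl-3,5-bis(methoxymethoxy)phenoxy]but-2-enoate
Product: 5 ethyl 2-[(3R)-5,7-bis(methoxymethoxy)-4-oxochroman-3-yl]acetate
Conditions: (5aS,10bR)-2-(pentafluorophenyl)-5a,10b-dihydro-4H,6H-indeno[2,1-b][1,2,4]triazolo[4,3-d][1,4]oxazin-2-ium tetrafluoroborate (20 mol %), KN(SiMe3)2 (18 mol %), toluene, 23 °C
Reagents that add atoms: none
Why: Enantioselective intramolecular Stetter reaction: the triazolylidene turns the formyl carbon into an acyl anion equivalent that adds 6-exo-trig to the enoate β-carbon and forms C3–C4. C3 is set in this bond formation because the indane wall of the catalyst shields one face of the enoate. Less base than azolium salt is used so that no strong base is left to epimerise 5.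

Step 4
Reactants: 5 ethyl 2-[(3R)-5,7-bis(methoxymethoxy)-4-oxochroman-3-yl]acetate
Product: 6 ethyl 2-[(3R,4S)-4-hydroxy-5,7-bis(methoxymethoxy)chroman-3-yl]acetate (trans)
Conditions: (R)-1-methyl-3,3-diphenyltetrahydro-1H,3H-pyrrolo[1,2-c][1,3,2]oxazaborole (20 mol %), BH3·SMe2, THF, −20 °C; MeOH
Reagents that add atoms: none
Why: Corey–Bakshi–Shibata reduction: with ring A as the large group the (R)-catalyst should deliver hydride to the face that gives 4S, which is also the face of axial attack on the half-chair with an equatorial C3 side chain, so catalyst and substrate reinforce each other towards the trans alcohol. The medium is not basic, so C3 is safe, and any (3S) material becomes the cis diastereomer and can be separated. Low temperature guards against over-reduction of the electron-rich benzylic position.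

Step 5
Reactants: 6 ethyl 2-[(3R,4S)-4-hydroxy-5,7-bis(methoxymethoxy)chroman-3-yl]acetate
Product: 7 ethyl 2-[(3R,4S)-5,7-bis(methoxymethoxy)-4-(triethylsilyloxy)chroman-3-yl]acetate
Conditions: Et3SiCl, imidazole, DMF, 0 to 23 °C
Reagents that add atoms: chlorotriethylsilane, CC[Si](Cl)(CC)CC
Why: Imidazole-promoted silylation under acid-free conditions, run directly after step 4 to forestall lactonisation of the γ-hydroxy ester; the triethylsilyl group is chosen for its later release beside an aryl triisopropylsilyl ether.

Step 6
Reactants: 7 ethyl 2-[(3R,4S)-5,7-bis(methoxymethoxy)-4-(triethylsilyloxy)chroman-3-yl]acetate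
Product: 8 2-[(3R,4S)-5,7-bis(methoxymethoxy)-4-(triethylsilyloxy)chroman-3-yl]-N-methoxy-N-methylacetamide
Conditions: MeNH(OMe)·HCl, iPrMgCl, THF, −20 to 0 °C
Reagents that add atoms: N,O-dimethylhydroxylamine hydrochloride, CNOC.Cl
Why: Weinreb amide synthesis by aminolysis of the ester with the magnesium amide made in the flask; silyl ether, acetals and both stereocentres are inert to these conditions.

Step 7
Reactants: 8 2-[(3R,4S)-5,7-bis(methoxymethoxy)-4-(triethylsilyloxy)chroman-3-yl]-N-methoxy-N-methylacetamide
Product: 9 1-[(3R,4S)-5,7-bis(methoxymethoxy)-4-(triethylsilyloxy)chroman-3-yl]but-3-en-2-one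
Conditions: CH2=CHMgBr, THF, −78 to 0 °C; poured into cold aq NaHSO4/Et2O
Reagents that add atoms: vinylmagnesium bromide, C=C[Mg]Br
Why: Weinreb ketone synthesis: magnesium chelation by the N-methoxy group holds the reaction at mono-addition until the quench. The cold inverse acidic quench protonates the released hydroxylamine before it can add to the new enone, and the short two-phase contact spares the C4 silyl ether.

Step 8
Reactants: 9 1-[(3R,4S)-5,7-bis(methoxymethoxy)-4-(triethylsilyloxy)chroman-3-yl]but-3-en-2-one
Product: 11 1-diazo-1-[(3R,4S)-5,7-bis(methoxymethoxy)-4-(triethylsilyloxy)chroman-3-yl]but-3-en-2-one, via trifluoroacetyl ketone 10 (not isolated)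
Conditions: LiN(SiMe3)2, THF, −78 °C; CF3CO2CH2CF3; aq NH4Cl; then MeSO2N3, Et3N, H2O (1 equiv), MeCN, 23 °C
Reagents that add atoms: methanesulfonyl azide, CS(=O)(=O)N=[N+]=[N-]; 2,2,2-trifluoroethyl trifluoroacetate, O=C(OCC(F)(F)F)C(F)(F)F (trifluoroacetyl group stays only in 10)
Why: Detrifluoroacetylative diazo transfer, the variant of the Regitz reaction designed for base-sensitive enones: the CH2 next to C3 is the only enolisable position, its kinetic lithium enolate is acylated to 10, and the activated methine then takes N2 from the azide while the trifluoroacetyl group leaves as the N-sulfonyl amide. C3 and C4 are not touched; 11 is kept cold and dark and is used at once.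

Step 9
Reactants: 12 4-methylpent-3-enoic acid
Product: 13 ethyl 4-methylpent-3-enoate
Conditions: EtI, K2CO3, DMF, 23 °C
Reagents that add atoms: iodoethane, CCI
Why: Carboxylate O-alkylation; it avoids the acid of a Fischer esterification, which would lactonise this β,γ-unsaturated acid or move its alkene.

Step 10
Reactants: 13 ethyl 4-methylpent-3-enoate
Product: 16 triisopropyl[(5-methylhex-4-en-1-yn-1-yl)oxy]silane, via dibromo enolate 14 (not isolated), via lithium ynolate 15 (not isolated)
Conditions: CH2Br2, lithium 2,2,6,6-tetramethylpiperidide, THF, −78 °C; 13; n-BuLi, −78 to 23 °C; iPr3SiCl, −78 to 0 °C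
Reagents that add atoms: dibromomethane, BrCBr; chlorotriisopropylsilane, CC(C)[Si](Cl)(C(C)C)C(C)C
Why: Kowalski ester homologation stopped at the ynolate: LiCHBr2 adds to the ester, enolisation gives 14, and bromine–lithium exchange triggers the 1,2-shift of the prenyl group to give 15. The bulky chlorosilane silylates 15 on oxygen rather than carbon. The ester is added to preformed LiCHBr2 at −78 °C so that addition outruns deprotonation of the doubly activated CH2.

Step 11
Reactants: 11 1-diazo-1-[(3R,4S)-5,7-bis(methoxymethoxy)-4-(triethylsilyloxy)chroman-3-yl]but-3-en-2-one; 16 triisopropyl[(5-methylhex-4-en-1-yn-1-yl)oxy]silane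
Product: 21 4-[(3R,4S)-5,7-bis(methoxymethoxy)-4-(triethylsilyloxy)chroman-3-yl]-2-(3-methylbut-2-en-1-yl)-3-(triisopropylsilyloxy)phenol, via vinylketene 17 (not isolated), via vinylcyclobutenone 18 (not isolated), via dienylketene 19 (not isolated), via cyclohexadienone 20 (not isolated)
Conditions: 16 (2 equiv), degassed toluene (0.05 M), hν (300 nm), 20 °C; then 100 °C
Reagents that add atoms: none
Why: Excitation of the s-Z rotamer of 11 expels N2 while the vinyl group moves from the carbonyl carbon to the diazo carbon (photochemical Wolff rearrangement, which makes C1'–C6') and gives vinylketene 17. The polarised alkyne 16 then adds in a (2+2) sense, its nucleophilic prenyl-bearing carbon to the ketene carbonyl carbon (C3'–C4') and its oxygen-bearing carbon to the ketene α-carbon (C1'–C2'), so that 18 is a 4-vinylcyclobut-2-enone. Heating cleaves the former ketene C=C bond of 18 in a reversible conrotatory 4π opening to 19; only the isomer with the vinyl group turned towards the ketene can react on, and the other returns to 18. Ring B closes by a disrotatory 6π electrocyclisation of 19 (C4'–C5'), and 20 tautomerises to phenol 21. The closest known reaction type is the diazo ketone version of the Danheiser benzannulation with a siloxyalkyne. No lasting stereocentre is formed: the quaternary carbon of 18 disappears on ring opening, and C3 and C4 are spectators because H3 is not acidic at the carbinol level. The selectivity needed is the orientation of the (2+2) step, secured by the donor oxygen of 16, together with preference for the ynol ether over the far less nucleophilic prenyl alkene. The result is O4' free, O2' silylated and the prenyl group between them.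

Step 12
Reactants: 21 4-[(3R,4S)-5,7-bis(methoxymethoxy)-4-(triethylsilyloxy)chroman-3-yl]-2-(3-methylbut-2-en-1-yl)-3-(triisopropylsilyloxy)phenol
Product: 24 (3R,4S)-3-[2,2-dimethyl-5-(triisopropylsilyloxy)-2H-chromen-6-yl]-5,7-bis(methoxymethoxy)-4-(triethylsilyloxy)chroman, via selenide 22 (not isolated), via selenoxide 23 (not isolated)
Conditions: PhSeCl, K2CO3, CH2Cl2, −78 °C; then 30% H2O2, THF, 0 to 23 °C
Reagents that add atoms: benzeneselenenyl chloride, Cl[Se]c1ccccc1 (selenium and phenyl stay only in 22 and 23); hydrogen peroxide, OO (oxygen stays only in 23)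
Why: Phenylselenoetherification followed by selenoxide syn elimination: the seleniranium ion of the trisubstituted alkene is opened by O4' at its tertiary carbon (6-endo, Markovnikov), and 23 can eliminate only towards the benzylic CH2 because the other neighbour is quaternary. The reagent addresses the alkene and leaves the hydride-donor positions C4–H and C3–H alone. Carbonate takes up HCl and keeps the seleninic acid as its salt, so that it does not epoxidise the chromene.

Step 13
Reactants: 24 (3R,4S)-3-[2,2-dimethyl-5-(triisopropylsilyloxy)-2H-chromen-6-yl]-5,7-bis(methoxymethoxy)-4-(triethylsilyloxy)chroman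
Product: 25 (3R,4S)-3-[2,2-dimethyl-5-(triisopropylsilyloxy)-2H-chromen-6-yl]-5,7-bis(methoxymethoxy)chroman-4-ol
Conditions: HF·pyridine, pyridine, THF, 0 °C
Reagents that add atoms: none
Why: Selective desilylation: acidic fluoride sources cleave alkyl triethylsilyl ethers much faster than hindered aryl triisopropylsilyl ethers, the reverse of the order seen with naked fluoride. Excess pyridine should keep the medium too weakly acidic to ionise the C4–O bond.

Step 14
Reactants: 25 (3R,4S)-3-[2,2-dimethyl-5-(triisopropylsilyloxy)-2H-chromen-6-yl]-5,7-bis(methoxymethoxy)chroman-4-ol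
Product: 26 (3R)-3-[2,2-dimethyl-5-(triisopropylsilyloxy)-2H-chromen-6-yl]-5,7-bis(methoxymethoxy)chroman-4-one
Conditions: Dess–Martin periodinane, NaHCO3, CH2Cl2, 0 to 23 °C
Reagents that add atoms: none
Why: Dess–Martin oxidation, fast and free of amine base; solid bicarbonate takes up the acetic acid but is too weak and too insoluble to enolise 26. The silyl group on O2' prevents phenol oxidation and ring closure onto C4.

Step 15
Reactants: 26 (3R)-3-[2,2-dimethyl-5-(triisopropylsilyloxy)-2H-chromen-6-yl]-5,7-bis(methoxymethoxy)chroman-4-one
Product: 27 (3R)-3-[2,2-dimethyl-5-(triisopropylsilyloxy)-2H-chromen-6-yl]-5,7-dihydroxychroman-4-one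
Conditions: ZnBr2, n-PrSH, CH2Cl2, 0 °C, minutes
Reagents that add atoms: none
Why: Lewis acid and thiol cleavage of aryl methoxymethyl ethers: ZnBr2 activates the acetal and the thiol traps the oxocarbenium ion. A few minutes in an aprotic, non-basic medium leave far less time for enolisation of C3 than hours in protic acid would. O2' is still silylated and cannot attack the activated ketone.

Step 16
Reactants: 27 (3R)-3-[2,2-dimethyl-5-(triisopropylsilyloxy)-2H-chromen-6-yl]-5,7-dihydroxychroman-4-one
Product: 28 (3R)-5,7-dihydroxy-3-(5-hydroxy-2,2-dimethyl-2H-chromen-6-yl)chroman-4-one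
Conditions: Bu4NF, AcOH (1:1), THF, 0 °C
Reagents that add atoms: none
Why: Fluoride cleavage of an aryl silyl ether; acetic acid buffers fluoride and the released phenoxide so that the medium stays below the basicity needed to enolise C3.

## Compound list

1 | 2,4,6-trihydroxybenzaldehyde | O=Cc1c(O)cc(O)cc1O | starting material
2 | 2-hydroxy-4,6-bis(methoxymethoxy)benzaldehyde | O=Cc1c(O)cc(OCOC)cc1OCOC | intermediate
3 | ethyl (E)-4-bromobut-2-enoate | CCOC(=O)/C=C/CBr | starting material
4 | ethyl (E)-4-[2-formyl-3,5-bis(methoxymethoxy)phenoxy]but-2-enoate | CCOC(=O)/C=C/COc1cc(OCOC)cc(OCOC)c1C=O | intermediate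
5 | ethyl 2-[(3R)-5,7-bis(methoxymethoxy)-4-oxochroman-3-yl]acetate | CCOC(=O)C[C@@H]1COc2cc(OCOC)cc(OCOC)c2C1=O | intermediate
6 | ethyl 2-[(3R,4S)-4-hydroxy-5,7-bis(methoxymethoxy)chroman-3-yl]acetate | CCOC(=O)C[C@@H]1COc2cc(OCOC)cc(OCOC)c2[C@H]1O | intermediate
7 | ethyl 2-[(3R,4S)-5,7-bis(methoxymethoxy)-4-(triethylsilyloxy)chroman-3-yl]acetate | CCOC(=O)C[C@@H]1COc2cc(OCOC)cc(OCOC)c2[C@H]1O[Si](CC)(CC)CC | intermediate
8 | 2-[(3R,4S)-5,7-bis(methoxymethoxy)-4-(triethylsilyloxy)chroman-3-yl]-N-methoxy-N-methylacetamide | CON(C)C(=O)C[C@@H]1COc2cc(OCOC)cc(OCOC)c2[C@H]1O[Si](CC)(CC)CC | intermediate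
9 | 1-[(3R,4S)-5,7-bis(methoxymethoxy)-4-(triethylsilyloxy)chroman-3-yl]but-3-en-2-one | C=CC(=O)C[C@@H]1COc2cc(OCOC)cc(OCOC)c2[C@H]1O[Si](CC)(CC)CC | intermediate
10 | 3-Chr-1,1,1-trifluorohex-5-ene-2,4-dione (enolised, configuration at the methine carbon undefined) | C=CC(=O)C(C(=O)C(F)(F)F)[C@@H]1COc2cc(OCOC)cc(OCOC)c2[C@H]1O[Si](CC)(CC)CC | intermediate
11 | 1-diazo-1-[(3R,4S)-5,7-bis(methoxymethoxy)-4-(triethylsilyloxy)chroman-3-yl]but-3-en-2-one | C=CC(=O)C(=[N+]=[N-])[C@@H]1COc2cc(OCOC)cc(OCOC)c2[C@H]1O[Si](CC)(CC)CC | intermediate
12 | 4-methylpent-3-enoic acid | CC(C)=CCC(=O)O | starting material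
13 | ethyl 4-methylpent-3-enoate | CCOC(=O)CC=C(C)C | intermediate
14 | lithium 1,1-dibromo-5-methylhexa-1,4-dien-2-olate | [Li+].[O-]C(CC=C(C)C)=C(Br)Br | intermediate
15 | lithium 5-methylhex-4-en-1-yn-1-olate | [Li+].[O-]C#CCC=C(C)C | intermediate
16 | triisopropyl[(5-methylhex-4-en-1-yn-1-yl)oxy]silane | CC(C)=CCC#CO[Si](C(C)C)(C(C)C)C(C)C | intermediate
17 | 2-Chr-buta-1,3-dien-1-one (vinylketene) | C=CC(=C=O)[C@@H]1COc2cc(OCOC)cc(OCOC)c2[C@H]1O[Si](CC)(CC)CC | intermediate
18 | 4-Chr-2-(3-methylbut-2-en-1-yl)-3-(triisopropylsilyloxy)-4-vinylcyclobut-2-en-1-one (both epimers at ring carbon 4) | C=CC1([C@@H]2COc3cc(OCOC)cc(OCOC)c3[C@H]2O[Si](CC)(CC)CC)C(=O)C(CC=C(C)C)=C1O[Si](C(C)C)(C(C)C)C(C)C | intermediate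
19 | 4-Chr-2-(3-methylbut-2-en-1-yl)-3-(triisopropylsilyloxy)hexa-1,3,5-trien-1-one, vinyl group cis to the ketene arm | O=C=C(CC=C(C)C)/C(O[Si](C(C)C)(C(C)C)C(C)C)=C(\C=C)[C@@H]1COc2cc(OCOC)cc(OCOC)c2[C@H]1O[Si](CC)(CC)CC | intermediate
20 | 4-Chr-2-(3-methylbut-2-en-1-yl)-3-(triisopropylsilyloxy)cyclohexa-2,4-dien-1-one | O=C1CC=C([C@@H]2COc3cc(OCOC)cc(OCOC)c3[C@H]2O[Si](CC)(CC)CC)C(O[Si](C(C)C)(C(C)C)C(C)C)=C1CC=C(C)C | intermediate
21 | 4-[(3R,4S)-5,7-bis(methoxymethoxy)-4-(triethylsilyloxy)chroman-3-yl]-2-(3-methylbut-2-en-1-yl)-3-(triisopropylsilyloxy)phenol | CC(C)=CCc1c(O)ccc([C@@H]2COc3cc(OCOC)cc(OCOC)c3[C@H]2O[Si](CC)(CC)CC)c1O[Si](C(C)C)(C(C)C)C(C)C | intermediate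
22 | 6-Chr-2,2-dimethyl-3-(phenylselanyl)-5-(triisopropylsilyloxy)chroman (both epimers at the selenium-bearing carbon) | CC1(C)Oc2ccc([C@@H]3COc4cc(OCOC)cc(OCOC)c4[C@H]3O[Si](CC)(CC)CC)c(O[Si](C(C)C)(C(C)C)C(C)C)c2CC1[Se]c1ccccc1 | intermediate
23 | selenoxide of 22 | CC1(C)Oc2ccc([C@@H]3COc4cc(OCOC)cc(OCOC)c4[C@H]3O[Si](CC)(CC)CC)c(O[Si](C(C)C)(C(C)C)C(C)C)c2CC1[Se](=O)c1ccccc1 | intermediate
24 | (3R,4S)-3-[2,2-dimethyl-5-(triisopropylsilyloxy)-2H-chromen-6-yl]-5,7-bis(methoxymethoxy)-4-(triethylsilyloxy)chroman | CC1(C)C=Cc2c(ccc([C@@H]3COc4cc(OCOC)cc(OCOC)c4[C@H]3O[Si](CC)(CC)CC)c2O[Si](C(C)C)(C(C)C)C(C)C)O1 | intermediate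
25 | (3R,4S)-3-[2,2-dimethyl-5-(triisopropylsilyloxy)-2H-chromen-6-yl]-5,7-bis(methoxymethoxy)chroman-4-ol | CC1(C)C=Cc2c(ccc([C@@H]3COc4cc(OCOC)cc(OCOC)c4[C@H]3O)c2O[Si](C(C)C)(C(C)C)C(C)C)O1 | intermediate
26 | (3R)-3-[2,2-dimethyl-5-(triisopropylsilyloxy)-2H-chromen-6-yl]-5,7-bis(methoxymethoxy)chroman-4-one | CC1(C)C=Cc2c(ccc([C@@H]3COc4cc(OCOC)cc(OCOC)c4C3=O)c2O[Si](C(C)C)(C(C)C)C(C)C)O1 | intermediate
27 | (3R)-3-[2,2-dimethyl-5-(triisopropylsilyloxy)-2H-chromen-6-yl]-5,7-dihydroxychroman-4-one | CC1(C)C=Cc2c(ccc([C@@H]3COc4cc(O)cc(O)c4C3=O)c2O[Si](C(C)C)(C(C)C)C(C)C)O1 | intermediate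
28 | (3R)-5,7-dihydroxy-3-(5-hydroxy-2,2-dimethyl-2H-chromen-6-yl)chroman-4-one | CC1(C)C=Cc2c(ccc([C@@H]3COc4cc(O)cc(O)c4C3=O)c2O)O1 | target

## Step count and least certain steps

Total: 16 steps. Longest linear sequence: 14 steps (steps 1–8 and 11–16). Steps 9 and 10 form the side branch.

**Step 11 (key step).**
- Most likely failure: loss of N2 from the s-E rotamer without concerted vinyl migration, followed by a hydrogen shift from C3 to the carbene centre, which erases the stereocentre.
- A second weakness is slow capture of the hindered, disubstituted ketene, which leaves time for ketene self-condensation.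
- The fallback reaches the same ketene without a carbene. It sets out from 7 and comes back at 17, and so at 21.
- The lithium enolate of 7 (LiN(iPr)2, THF, −78 °C) is added to acetaldehyde to give the aldol adduct F1.
- MeSO2Cl and Et3N give the mesylate F2, and DBU gives the ethylidene ester F3.
- KOSiMe3 in THF gives the acid F4, and 1-chloro-N,N,2-trimethylprop-1-en-1-amine gives the acid chloride F5 under neutral conditions.
- Et3N in toluene at 80–100 °C in the presence of 16 then removes HCl in a 1,4 sense from the ethylidene methyl group. This is the known route from α,β-unsaturated acid chlorides to vinylketenes.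

**Step 3.**
- Most likely failure: sluggish addition of the bulky carbene to a formyl group that is electron-rich and flanked by two oxygens. The longer times or heating then needed would erode the configuration at C3 through enolisation or reversible ring opening.
- The fallback moves the stereochemical decision to the reduction. It sets out from 4 and comes back at 6.
- A small achiral carbene (3-benzyl-5-(2-hydroxyethyl)-4-methylthiazolium chloride, Et3N, dioxane, 70 °C) gives the racemic keto ester F6.
- The conditions of step 4 then reduce both enantiomers with catalyst control at C4. The (3R) half becomes trans-6 and the (3S) half becomes the cis hydroxy ester F7, which is removed by chromatography.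
- The price is half of the material.

**Step 8.**
- Most likely failure: conjugate addition of the amide base or of the newly formed enolate to unreacted vinyl ketone, with oligomerisation, because the acceptor terminus is unsubstituted.
- The fallback separates enolisation from enolate release, so that enolate and enone never coexist. It sets out from 9 and comes back at 10, and so at 11.
- Soft enolisation (Me3SiOTf, Et3N, CH2Cl2, −20 °C) gives the silyl dienol ether F8, which is isolated.
- MeLi in THF releases the lithium enolate in the absence of any enone. CF3CO2CH2CF3 at −78 °C then gives 10, and the azide stage follows as before.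

**Step 12.**
- Most likely failure: electrophilic attack of selenium on C6 or C8 of ring A in competition with the alkene, or partial 5-exo closure.
- The fallback changes the mechanism from alkene activation to dehydrogenation. It sets out from 21 and comes back at 24.
- DDQ in toluene abstracts hydride from the benzylic, allylic CH2 of the prenyl group, and the resulting quinone methide closes by oxa-6π electrocyclisation.
- It is only the second choice because hydride loss from C4–H or C3–H can compete.

**Step 13.**
- Most likely failure: ionisation of the C4–O bond even in the buffered medium, followed by proton loss from C3, or creeping loss of the aryl silyl group during a slow reaction.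
- The fallback gives up the silyl differentiation. It sets out from 24 and comes back at 28.
- Bu4NF in THF removes both silyl groups under basic conditions to give the diol F9.
- MOMCl and iPr2NEt protect the phenol in preference to the hindered secondary alcohol to give the acetal alcohol F10.
- Dess–Martin periodinane with NaHCO3 gives the tris-acetal ketone F11, and ZnBr2 with n-PrSH releases all three phenols at once.
- The step count is unchanged, but O2' is exposed to the Lewis acid in the last step.

**Step 15.**
- Most likely failure: partial enolisation of the zinc-activated ketone with erosion of C3, or addition of the thiol to the ring D alkene.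
- The fallback replaces acetal cleavage by acetal-to-silyl exchange under weakly basic conditions and merges the last two steps. It sets out from 26 and comes back at 28.
- Me3SiOTf and 2,2'-bipyridyl in MeCN at 0 °C convert both aryl acetals into the bis(trimethylsilyl) ether F12.
- The buffered fluoride of step 16 then removes all three silyl groups together.

## Further compounds

F1 | step 11 | ethyl 2-Chr-3-hydroxybutanoate (mixture at the two new centres) | CCOC(=O)C(C(C)O)[C@@H]1COc2cc(OCOC)cc(OCOC)c2[C@H]1O[Si](CC)(CC)CC
F2 | step 11 | ethyl 2-Chr-3-(methylsulfonyloxy)butanoate | CCOC(=O)C(C(C)OS(C)(=O)=O)[C@@H]1COc2cc(OCOC)cc(OCOC)c2[C@H]1O[Si](CC)(CC)CC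
F3 | step 11 | ethyl 2-Chr-but-2-enoate (E/Z mixture) | CCOC(=O)C(=CC)[C@@H]1COc2cc(OCOC)cc(OCOC)c2[C@H]1O[Si](CC)(CC)CC
F4 | step 11 | 2-Chr-but-2-enoic acid | OC(=O)C(=CC)[C@@H]1COc2cc(OCOC)cc(OCOC)c2[C@H]1O[Si](CC)(CC)CC
F5 | step 11 | 2-Chr-but-2-enoyl chloride | ClC(=O)C(=CC)[C@@H]1COc2cc(OCOC)cc(OCOC)c2[C@H]1O[Si](CC)(CC)CC
F6 | step 3 | racemic ethyl 2-[5,7-bis(methoxymethoxy)-4-oxochroman-3-yl]acetate | CCOC(=O)CC1COc2cc(OCOC)cc(OCOC)c2C1=O
F7 | step 3 | ethyl 2-[(3S,4S)-4-hydroxy-5,7-bis(methoxymethoxy)chroman-3-yl]acetate (cis) | CCOC(=O)C[C@H]1COc2cc(OCOC)cc(OCOC)c2[C@H]1O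
F8 | step 8 | (Z)-1-Chr-2-(trimethylsilyloxy)buta-1,3-diene | C=C/C(O[Si](C)(C)C)=C/[C@@H]1COc2cc(OCOC)cc(OCOC)c2[C@H]1O[Si](CC)(CC)CC
F0 | step 12 | none | none
F9 | step 13 | (3R,4S)-3-(5-hydroxy-2,2-dimethyl-2H-chromen-6-yl)-5,7-bis(methoxymethoxy)chroman-4-ol | CC1(C)C=Cc2c(ccc([C@@H]3COc4cc(OCOC)cc(OCOC)c4[C@H]3O)c2O)O1
F10 | step 13 | (3R,4S)-3-[5-(methoxymethoxy)-2,2-dimethyl-2H-chromen-6-yl]-5,7-bis(methoxymethoxy)chroman-4-ol | CC1(C)C=Cc2c(ccc([C@@H]3COc4cc(OCOC)cc(OCOC)c4[C@H]3O)c2OCOC)O1
F11 | step 13 | (3R)-3-[5-(methoxymethoxy)-2,2-dimethyl-2H-chromen-6-yl]-5,7-bis(methoxymethoxy)chroman-4-one | CC1(C)C=Cc2c(ccc([C@@H]3COc4cc(OCOC)cc(OCOC)c4C3=O)c2OCOC)O1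
F12 | step 15 | (3R)-3-[2,2-dimethyl-5-(triisopropylsilyloxy)-2H-chromen-6-yl]-5,7-bis(trimethylsilyloxy)chroman-4-one | CC1(C)C=Cc2c(ccc([C@@H]3COc4cc(O[Si](C)(C)C)cc(O[Si](C)(C)C)c4C3=O)c2O[Si](C(C)C)(C(C)C)C(C)C)O1
A1 | alternative 1 | 2-[2-(5-hydroxy-2,2-dimethyl-2H-chromen-6-yl)-2-(4-methylphenylsulfonyl)ethoxy]-4,6-bis(methoxymethoxy)benzaldehyde (racemic at the sulfone carbon) | CC1(C)C=Cc2c(ccc(C(COc3cc(OCOC)cc(OCOC)c3C=O)S(=O)(=O)c3ccc(C)cc3)c2O)O1
A2 | alternative 1 | ortho-quinone methide of ring B carrying the ring A aldehyde ether on its exocyclic carbon | CC1(C)C=CC2=C(O1)C=CC(=CCOc1cc(OCOC)cc(OCOC)c1C=O)C2=O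
A3 | alternative 1 | (3R)-3-(5-hydroxy-2,2-dimethyl-2H-chromen-6-yl)-5,7-bis(methoxymethoxy)chroman-4-one | CC1(C)C=Cc2c(ccc([C@@H]3COc4cc(OCOC)cc(OCOC)c4C3=O)c2O)O1
A4 | alternative 2 | 2-diazo-1-[4-(tert-butyldimethylsilyloxy)-2,6-dimethoxyphenyl]-2-[5-(tert-butyldiphenylsilyloxy)-2,2-dimethyl-2H-chromen-6-yl]ethanone | COc1cc(O[Si](C)(C)C(C)(C)C)cc(OC)c1C(=O)C(=[N+]=[N-])c1ccc2OC(C)(C)C=Cc2c1O[Si](c1ccccc1)(c1ccccc1)C(C)(C)C
A5 | alternative 2 | (3R)-7-(tert-butyldimethylsilyloxy)-3-[5-(tert-butyldiphenylsilyloxy)-2,2-dimethyl-2H-chromen-6-yl]-5-methoxychroman-4-one | CC1(C)C=Cc2c(ccc([C@@H]3COc4cc(O[Si](C)(C)C(C)(C)C)cc(OC)c4C3=O)c2O[Si](c5ccccc5)(c5ccccc5)C(C)(C)C)O1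
A6 | alternative 3 | (2R,3S)-3-[2-bromo-4,6-bis(methoxymethoxy)phenyl]-3-(tert-butyldimethylsilyloxy)-2-[5-(methoxymethoxy)-2,2-dimethyl-2H-chromen-6-yl]propan-1-ol | CC1(C)C=Cc2c(ccc([C@H](CO)[C@H](O[Si](C)(C)C(C)(C)C)c3c(Br)cc(OCOC)cc3OCOC)c2OCOC)O1
A7 | alternative 3 | (3R,4S)-4-(tert-butyldimethylsilyloxy)-3-[5-(methoxymethoxy)-2,2-dimethyl-2H-chromen-6-yl]-5,7-bis(methoxymethoxy)chroman | CC1(C)C=Cc2c(ccc([C@@H]3COc4cc(OCOC)cc(OCOC)c4[C@H]3O[Si](C)(C)C(C)(C)C)c2OCOC)O1
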